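**Retrosynthetic overview**
1. Side chain last: the (E)-alkene comes from a (Z)-enol triflate of a C5 ketone by Negishi methylation; the ketone comes from a C5 aldehyde and an alkyllithium made by an Evans syn-aldol sequence.
2. Oxirane: hydroxyl-directed epoxidation of the C1=C6 alkene of a cyclohexa-2,4-dienylmethanol (CH2OH on C5).
3. Carbocycle: formal [3+3] annulation of (2-methylallylidene)triphenylphosphorane with the alkylidene acetoacetate of a 2-acetylpyranone; one operation forms C3–C4 and C1–C6 (as C1=C6).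
4. Enabling feature: in the cyclohexene ring the quaternary C4 and the oxirane carbon C6 are 1,3-related through C5, which bears a carbon substituent, so C4–C5–C6 is the β-carbon, α-carbon and ketone carbon of an alkylidene acetoacetate, while C1–C2(Me)=C3 is a 2-methylallyl unit; the oxirane C1–C6 bond is the σ-bond of a Wittig-made alkene.
5. Ring order: pyranone (triketide lactonisation, step 2), cyclohexadiene (step 5), oxirane (step 7).

Key step: step 5

Remark (numbering): locants in the text are those of the target's 7-oxabicyclo[4.1.0]hept-2-ene core (C1 and C6 oxirane carbons, C2=C3, C4 quaternary, C5 side-chain carbon) and are kept for the corresponding carbons of all intermediates.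
Remark (assumption): the (−)-menthyl ester is assumed to act mainly as a resolving handle, the two C4-epimeric menthyl esters from step 5 being separable by chromatography or crystallisation; the antipodal menthyl ester would serve equally.

**Step 1**
Reactants: 1 methyl 2-methyl-3-oxopentanoate; 2 methyl 2,2-dimethoxypropanoate
Product: 3 methyl 6,6-dimethoxy-2,4-dimethyl-3,5-dioxoheptanoate
Conditions: NaH, THF, 0 °C; n-BuLi, 0 °C; then 2, 0 °C → rt; aq. HCl work-up
Reagents that add atoms: none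
Why: Claisen-type γ-acylation of the β-keto ester dianion, whose more basic terminal carbanion attacks the ester of 2, which has no enolisable α-hydrogen.

**Step 2**
Reactants: 3 methyl 6,6-dimethoxy-2,4-dimethyl-3,5-dioxoheptanoate
Product: 5 6-acetyl-4-hydroxy-3,5-dimethyl-2H-pyran-2-one, via ketal pyranone 4 (not isolated)
Conditions: DBU, toluene, 80 °C; then 2 M HCl, THF, rt
Reagents that add atoms: water, O
Why: Base-mediated lactonisation (the C5 enol oxygen attacks the methyl ester in a 6-exo-trig acyl substitution) gives the 4-hydroxy-2-pyranone, and acid-catalysed ketal hydrolysis then unmasks the acetyl group.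

**Step 3**
Reactants: 5 6-acetyl-4-hydroxy-3,5-dimethyl-2H-pyran-2-one
Product: 6 2-acetyl-6-methoxy-3,5-dimethyl-4H-pyran-4-one
Conditions: MeOTf, CH2Cl2, 0 °C → rt; aqueous work-up
Reagents that add atoms: methyl trifluoromethanesulfonate, COS(=O)(=O)C(F)(F)F
Why: Kinetic O-methylation at the lactone carbonyl oxygen of the 4-hydroxy-2-pyranone gives a 2-methoxy-4-hydroxypyrylium ion that loses a proton to the α-methoxy-γ-pyranone.

**Step 4**
Reactants: 6 2-acetyl-6-methoxy-3,5-dimethyl-4H-pyran-4-one; 7 (1R,2S,5R)-2-isopropyl-5-methylcyclohexyl 3-oxobutanoate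
Product: 8 (1R,2S,5R)-2-isopropyl-5-methylcyclohexyl 2-acetyl-3-(6-methoxy-3,5-dimethyl-4-oxo-4H-pyran-2-yl)but-2-enoate (E/Z mixture)
Conditions: TiCl4, pyridine, THF, 0 °C → rt
Reagents that add atoms: none
Why: TiCl4/pyridine-mediated Knoevenagel condensation of an electron-poor methyl ketone with a β-keto ester; the alkene geometry is irrelevant because both isomers lead to the same Michael adduct.

**Step 5**
Reactants: 8 (1R,2S,5R)-2-isopropyl-5-methylcyclohexyl 2-acetyl-3-(6-methoxy-3,5-dimethyl-4-oxo-4H-pyran-2-yl)but-2-enoate; 9 (2-methylprop-2-en-1-yl)triphenylphosphonium chloride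
Product: 13 (1R,2S,5R)-2-isopropyl-5-methylcyclohexyl (1R,6R)-6-(6-methoxy-3,5-dimethyl-4-oxo-4H-pyran-2-yl)-2,4,6-trimethylcyclohexa-2,4-diene-1-carboxylate, via phosphorus ylide 10 (not isolated), via zwitterionic Michael adduct 11 (not isolated), via allylic ylide 12 (not isolated)
Conditions: 9, KN(SiMe3)2 (slight deficit), THF, −78 → 0 °C; then 8, −78 °C → rt, then 50 °C; pH 7 buffer; diastereomers separated by chromatography or crystallisation
Reagents that add atoms: none
Why: The unhindered CH2 terminus (γ-carbon) of the allylic ylide 10 adds in a vinylogous Michael reaction to the β-carbon of the doubly activated alkene of 8 and so forms the C3–C4 bond and the quaternary centre; proton transfer within the vinylphosphonium/enolate zwitterion 11 gives the allylic ylide 12, whose α-carbon attacks the acetyl carbonyl in a 6-exo-trig sense and, through the oxaphosphetane and loss of Ph3PO, closes the carbocycle by intramolecular Wittig olefination, forming the C1=C6 bond whose σ-component is the later oxirane C–C bond. The closest known reaction type is the [3+3] cyclohexadiene annulation of allylidenetriphenylphosphorane with alkylidene acetoacetates (Michael addition followed by intramolecular Wittig reaction), here with a 2-methylallylidene ylide and a pyranonyl/methyl-substituted acceptor. C4 is created in the Michael step without dependable facial control, so both configurations are expected, and the menthyl ester, which doubles as the second activating group, serves as the resolving handle by which the (4R)-series diastereomer 13 is separated; C5, the epimerisable carbon between the two carbonyl groups of 11 and 12, should be set during ring closure under thermodynamic control with the ester trans to the bulkier pyranone. The step needs γ-1,4-addition to win over direct Wittig olefination of the ketone and over α-1,4-addition: the tetrasubstituted, twisted and doubly activated acceptor should make betaine formation at the ketone slow and reversible, an α-adduct has no productive exit because Ph3P is no leaving group, and the ester carbonyl is inert to the ylide so that only the ketone is olefinated. A slight deficit of base and a cold, neutral quench should keep the 2,4-diene from moving into conjugation with the ester.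

**Step 6**
Reactants: 13 (1R,2S,5R)-2-isopropyl-5-methylcyclohexyl (1R,6R)-6-(6-methoxy-3,5-dimethyl-4-oxo-4H-pyran-2-yl)-2,4,6-trimethylcyclohexa-2,4-diene-1-carboxylate
Product: 14 6-[(1R,6R)-6-(hydroxymethyl)-1,3,5-trimethylcyclohexa-2,4-dien-1-yl]-2-methoxy-3,5-dimethyl-4H-pyran-4-one
Conditions: i-Bu2AlH, CH2Cl2, −78 → −20 °C; aq. KNaC4H4O6 (tartrate) work-up
Reagents that add atoms: none
Why: Ester-to-alcohol reduction by i-Bu2AlH at low temperature, at which the vinylogous-ester carbonyl of the pyranone and the ring diene should be spared; the chiral alcohol is released.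

**Step 7**
Reactants: 14 6-[(1R,6R)-6-(hydroxymethyl)-1,3,5-trimethylcyclohexa-2,4-dien-1-yl]-2-methoxy-3,5-dimethyl-4H-pyran-4-one
Product: 15 6-[(1R,4R,5R,6S)-5-(hydroxymethyl)-2,4,6-trimethyl-7-oxabicyclo[4.1.0]hept-2-en-4-yl]-2-methoxy-3,5-dimethyl-4H-pyran-4-one
Conditions: VO(acac)2 (cat.), t-BuOOH (anhydrous), CH2Cl2, 0 °C
Reagents that add atoms: tert-butyl hydroperoxide, CC(C)(C)OO
Why: Hydroxyl-directed epoxidation, in which the vanadium alkoxide of the homoallylic alcohol should deliver oxygen only to the proximal C1=C6 alkene and to the face cis to the CH2OH-bearing C5 substituent, which is also the face away from the pyranone; this sets C1 and C6.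

**Step 8**
Reactants: 15 6-[(1R,4R,5R,6S)-5-(hydroxymethyl)-2,4,6-trimethyl-7-oxabicyclo[4.1.0]hept-2-en-4-yl]-2-methoxy-3,5-dimethyl-4H-pyran-4-one
Product: 16 (1R,4R,5S,6S)-4-(6-methoxy-3,5-dimethyl-4-oxo-4H-pyran-2-yl)-2,4,6-trimethyl-7-oxabicyclo[4.1.0]hept-2-ene-5-carbaldehyde
Conditions: Dess–Martin periodinane, pyridine, CH2Cl2, 0 °C
Reagents that add atoms: none
Why: Dess–Martin oxidation under buffered, non-basic conditions, chosen so that the epimerisable C5 of the β,γ-epoxy aldehyde is not exposed to base.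

**Step 9**
Reactants: 17 (4S)-4-benzyl-3-propanoyl-1,3-oxazolidin-2-one; 18 propanal
Product: 19 (4S)-4-benzyl-3-[(2S,3R)-3-hydroxy-2-methylpentanoyl]-1,3-oxazolidin-2-one
Conditions: Bu2BOTf, i-Pr2NEt, CH2Cl2, −78 → 0 °C; 18, −78 → 0 °C; H2O2, MeOH, pH 7 buffer
Reagents that add atoms: none
Why: Evans syn-aldol reaction, in which the Z-boron enolate reacts through a closed chair transition state and the auxiliary fixes the (2S,3R) configuration; C2 of this fragment becomes the side-chain methine of the target.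

**Step 10**
Reactants: 19 (4S)-4-benzyl-3-[(2S,3R)-3-hydroxy-2-methylpentanoyl]-1,3-oxazolidin-2-one
Product: 20 (4S)-4-benzyl-3-[(2S,3R)-3-{[tert-butyl(dimethyl)silyl]oxy}-2-methylpentanoyl]-1,3-oxazolidin-2-one
Conditions: TBSOTf, 2,6-lutidine, CH2Cl2, 0 °C
Reagents that add atoms: tert-butyldimethylsilyl trifluoromethanesulfonate, CC(C)(C)[Si](C)(C)OS(=O)(=O)C(F)(F)F
Why: Silylation of the secondary alcohol with a silyl triflate and a hindered base, which blocks retro-aldol cleavage in the next step.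

**Step 11**
Reactants: 20 (4S)-4-benzyl-3-[(2S,3R)-3-{[tert-butyl(dimethyl)silyl]oxy}-2-methylpentanoyl]-1,3-oxazolidin-2-one
Product: 21 (2R,3R)-3-{[tert-butyl(dimethyl)silyl]oxy}-2-methylpentan-1-ol
Conditions: LiBH4, MeOH (1 equiv), Et2O, 0 °C
Reagents that add atoms: none
Why: Reductive removal of the oxazolidinone by LiBH4 at the exocyclic carbonyl, without epimerisation of the α-stereocentre.

**Step 12**
Reactants: 21 (2R,3R)-3-{[tert-butyl(dimethyl)silyl]oxy}-2-methylpentan-1-ol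
Product: 22 tert-butyl{[(2S,3R)-1-iodo-2-methylpentan-3-yl]oxy}dimethylsilane
Conditions: I2, PPh3, imidazole, CH2Cl2, 0 °C → rt
Reagents that add atoms: iodine, [I][I]
Why: Appel-type iodination of the primary alcohol by SN2 displacement of the alkoxyphosphonium, which leaves both stereocentres untouched.

**Step 13**
Reactants: 22 tert-butyl{[(2S,3R)-1-iodo-2-methylpentan-3-yl]oxy}dimethylsilane; 16 (1R,4R,5S,6S)-4-(6-methoxy-3,5-dimethyl-4-oxo-4H-pyran-2-yl)-2,4,6-trimethyl-7-oxabicyclo[4.1.0]hept-2-ene-5-carbaldehyde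
Product: 24 6-[(1R,4R,5R,6S)-5-[(3R,4R)-4-{[tert-butyl(dimethyl)silyl]oxy}-1-hydroxy-3-methylhexyl]-2,4,6-trimethyl-7-oxabicyclo[4.1.0]hept-2-en-4-yl]-2-methoxy-3,5-dimethyl-4H-pyran-4-one (carbinol epimers), via alkyllithium 23 (not isolated)
Conditions: 22, t-BuLi (2 equiv), Et2O, −78 °C; then 16, −78 °C; H2O quench
Reagents that add atoms: none
Why: Iodine–lithium exchange gives the primary alkyllithium, which should add to the aldehyde faster than to the pyranone or the oxirane at −78 °C; the configuration of the new carbinol is irrelevant because it is oxidised in step 14.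

**Step 14**
Reactants: 24 6-[(1R,4R,5R,6S)-5-[(3R,4R)-4-{[tert-butyl(dimethyl)silyl]oxy}-1-hydroxy-3-methylhexyl]-2,4,6-trimethyl-7-oxabicyclo[4.1.0]hept-2-en-4-yl]-2-methoxy-3,5-dimethyl-4H-pyran-4-one
Product: 25 6-[(1R,4R,5S,6S)-5-[(3R,4R)-4-{[tert-butyl(dimethyl)silyl]oxy}-3-methylhexanoyl]-2,4,6-trimethyl-7-oxabicyclo[4.1.0]hept-2-en-4-yl]-2-methoxy-3,5-dimethyl-4H-pyran-4-one
Conditions: Dess–Martin periodinane, pyridine, CH2Cl2, 0 °C → rt
Reagents that add atoms: none
Why: Dess–Martin oxidation of the secondary alcohol under buffered conditions that spare the vinyl oxirane and the C5 stereocentre.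

**Step 15**
Reactants: 25 6-[(1R,4R,5S,6S)-5-[(3R,4R)-4-{[tert-butyl(dimethyl)silyl]oxy}-3-methylhexanoyl]-2,4,6-trimethyl-7-oxabicyclo[4.1.0]hept-2-en-4-yl]-2-methoxy-3,5-dimethyl-4H-pyran-4-one
Product: 27 (1Z,3R,4R)-4-{[tert-butyl(dimethyl)silyl]oxy}-1-[(1R,4R,5S,6S)-4-(6-methoxy-3,5-dimethyl-4-oxo-4H-pyran-2-yl)-2,4,6-trimethyl-7-oxabicyclo[4.1.0]hept-2-en-5-yl]-3-methylhex-1-en-1-yl trifluoromethanesulfonate, via potassium enolate 26 (not isolated)
Conditions: KN(SiMe3)2, THF, −78 °C; then PhNTf2, −78 → −40 °C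
Reagents that add atoms: N-phenylbis(trifluoromethanesulfonimide), O=S(=O)(N(c1ccccc1)S(=O)(=O)C(F)(F)F)C(F)(F)F
Why: Kinetic deprotonation by the hindered amide base should occur at the less hindered CH2 and not at the tertiary C5–H, and the bulky C5 substituent should favour the Z-enolate (oxygen cis to the chain), which is trapped on oxygen as the (Z)-enol triflate; this geometry fixes the (E)-alkene of the target.

**Step 16**
Reactants: 27 (1Z,3R,4R)-4-{[tert-butyl(dimethyl)silyl]oxy}-1-[(1R,4R,5S,6S)-4-(6-methoxy-3,5-dimethyl-4-oxo-4H-pyran-2-yl)-2,4,6-trimethyl-7-oxabicyclo[4.1.0]hept-2-en-5-yl]-3-methylhex-1-en-1-yl trifluoromethanesulfonate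
Product: 28 6-[(1R,4R,5S,6S)-5-[(2E,4R,5R)-5-{[tert-butyl(dimethyl)silyl]oxy}-4-methylhept-2-en-2-yl]-2,4,6-trimethyl-7-oxabicyclo[4.1.0]hept-2-en-4-yl]-2-methoxy-3,5-dimethyl-4H-pyran-4-one
Conditions: MeZnCl, Pd(PPh3)4 (cat.), THF, 0 °C → rt
Reagents that add atoms: methylzinc chloride, C[Zn]Cl
Why: Negishi cross-coupling of the enol triflate with retention of alkene geometry places the methyl group cis to the chain and so gives the (E)-trisubstituted alkene; oxidative addition into the electron-poor enol triflate is expected to be faster than ionisation of the hindered trisubstituted vinyl oxirane.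

**Step 17**
Reactants: 28 6-[(1R,4R,5S,6S)-5-[(2E,4R,5R)-5-{[tert-butyl(dimethyl)silyl]oxy}-4-methylhept-2-en-2-yl]-2,4,6-trimethyl-7-oxabicyclo[4.1.0]hept-2-en-4-yl]-2-methoxy-3,5-dimethyl-4H-pyran-4-one
Product: 29 6-[(1R,4R,5S,6S)-5-[(2E,4R,5R)-5-hydroxy-4-methylhept-2-en-2-yl]-2,4,6-trimethyl-7-oxabicyclo[4.1.0]hept-2-en-4-yl]-2-methoxy-3,5-dimethyl-4H-pyran-4-one
Conditions: Bu4NF, THF, 0 °C → rt
Reagents that add atoms: none
Why: Fluoride-mediated cleavage of the silyl ether under non-acidic conditions that the vinyl oxirane should tolerate.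

**Step 18**
Reactants: 29 6-[(1R,4R,5S,6S)-5-[(2E,4R,5R)-5-hydroxy-4-methylhept-2-en-2-yl]-2,4,6-trimethyl-7-oxabicyclo[4.1.0]hept-2-en-4-yl]-2-methoxy-3,5-dimethyl-4H-pyran-4-one
Product: 30 2-methoxy-3,5-dimethyl-6-[(1R,4R,5S,6S)-2,4,6-trimethyl-5-[(2E,4R)-4-methyl-5-oxohept-2-en-2-yl]-7-oxabicyclo[4.1.0]hept-2-en-4-yl]-4H-pyran-4-one
Conditions: Dess–Martin periodinane, pyridine, CH2Cl2, 0 °C
Reagents that add atoms: none
Why: Buffered Dess–Martin oxidation of the secondary alcohol, a neutral method expected to leave the α-stereocentre of the β,γ-unsaturated ketone and the alkene position unchanged.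

**Compound list**
1 | methyl 2-methyl-3-oxopentanoate | CCC(=O)C(C)C(=O)OC | starting material
2 | methyl 2,2-dimethoxypropanoate | COC(=O)C(C)(OC)OC | starting material
3 | methyl 6,6-dimethoxy-2,4-dimethyl-3,5-dioxoheptanoate (diastereomer and tautomer mixture) | COC(=O)C(C)C(=O)C(C)C(=O)C(C)(OC)OC | intermediate
4 | 6-(1,1-dimethoxyethyl)-4-hydroxy-3,5-dimethyl-2H-pyran-2-one | COC(C)(OC)C1=C(C)C(O)=C(C)C(=O)O1 | intermediate
5 | 6-acetyl-4-hydroxy-3,5-dimethyl-2H-pyran-2-one | CC(=O)C1=C(C)C(O)=C(C)C(=O)O1 | intermediate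
6 | 2-acetyl-6-methoxy-3,5-dimethyl-4H-pyran-4-one | CC(=O)c1oc(OC)c(C)c(=O)c1C | intermediate
7 | (1R,2S,5R)-2-isopropyl-5-methylcyclohexyl 3-oxobutanoate [(−)-menthyl acetoacetate] | C[C@@H]1CC[C@H]([C@@H](C1)OC(=O)CC(C)=O)C(C)C | starting material
8 | (1R,2S,5R)-2-isopropyl-5-methylcyclohexyl 2-acetyl-3-(6-methoxy-3,5-dimethyl-4-oxo-4H-pyran-2-yl)but-2-enoate (E/Z mixture) | C[C@@H]1CC[C@H]([C@@H](C1)OC(=O)C(C(C)=O)=C(C)c1oc(OC)c(C)c(=O)c1C)C(C)C | intermediate
9 | (2-methylprop-2-en-1-yl)triphenylphosphonium chloride | C=C(C)C[P+](c1ccccc1)(c1ccccc1)c1ccccc1.[Cl-] | starting material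
10 | (2-methylprop-2-en-1-ylidene)triphenylphosphorane | C=C(C)C=P(c1ccccc1)(c1ccccc1)c1ccccc1 | intermediate
11 | zwitterionic Michael adduct: menthyl β-keto ester enolate whose β-carbon (future C4, configuration as in 13) carries methyl, the pyranonyl group and a 2-methyl-3-(triphenylphosphonio)prop-2-enyl group | C[C@@H]1CC[C@H]([C@@H](C1)OC(=O)C(=C(C)[O-])[C@](C)(c1oc(OC)c(C)c(=O)c1C)CC(C)=C[P+](c1ccccc1)(c1ccccc1)c1ccccc1)C(C)C | intermediate
12 | allylic ylide tautomer of 11 (keto ester form, Z-alkene between future C2 and C3) | C[C@@H]1CC[C@H]([C@@H](C1)OC(=O)C(C(C)=O)[C@](C)(c1oc(OC)c(C)c(=O)c1C)/C=C(\C=P(c1ccccc1)(c1ccccc1)c1ccccc1)C)C(C)C | intermediate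
13 | (1R,2S,5R)-2-isopropyl-5-methylcyclohexyl (1R,6R)-6-(6-methoxy-3,5-dimethyl-4-oxo-4H-pyran-2-yl)-2,4,6-trimethylcyclohexa-2,4-diene-1-carboxylate (ester trans to the pyranone) | C[C@@H]1CC[C@H]([C@@H](C1)OC(=O)[C@@H]1C(C)=CC(C)=C[C@@]1(C)c1oc(OC)c(C)c(=O)c1C)C(C)C | intermediate
14 | 6-[(1R,6R)-6-(hydroxymethyl)-1,3,5-trimethylcyclohexa-2,4-dien-1-yl]-2-methoxy-3,5-dimethyl-4H-pyran-4-one | OC[C@@H]1C(C)=CC(C)=C[C@@]1(C)c1oc(OC)c(C)c(=O)c1C | intermediate
15 | 6-[(1R,4R,5R,6S)-5-(hydroxymethyl)-2,4,6-trimethyl-7-oxabicyclo[4.1.0]hept-2-en-4-yl]-2-methoxy-3,5-dimethyl-4H-pyran-4-one (oxirane cis to CH2OH, trans to the pyranone) | OC[C@@H]1[C@]2(C)O[C@@H]2C(C)=C[C@@]1(C)c1oc(OC)c(C)c(=O)c1C | intermediate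
16 | (1R,4R,5S,6S)-4-(6-methoxy-3,5-dimethyl-4-oxo-4H-pyran-2-yl)-2,4,6-trimethyl-7-oxabicyclo[4.1.0]hept-2-ene-5-carbaldehyde | O=C[C@@H]1[C@]2(C)O[C@@H]2C(C)=C[C@@]1(C)c1oc(OC)c(C)c(=O)c1C | intermediate
17 | (4S)-4-benzyl-3-propanoyl-1,3-oxazolidin-2-one | CCC(=O)N1C(=O)OC[C@@H]1Cc1ccccc1 | starting material
18 | propanal | CCC=O | starting material
19 | (4S)-4-benzyl-3-[(2S,3R)-3-hydroxy-2-methylpentanoyl]-1,3-oxazolidin-2-one | CC[C@@H](O)[C@H](C)C(=O)N1C(=O)OC[C@@H]1Cc1ccccc1 | intermediate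
20 | (4S)-4-benzyl-3-[(2S,3R)-3-{[tert-butyl(dimethyl)silyl]oxy}-2-methylpentanoyl]-1,3-oxazolidin-2-one | CC[C@@H](O[Si](C)(C)C(C)(C)C)[C@H](C)C(=O)N1C(=O)OC[C@@H]1Cc1ccccc1 | intermediate
21 | (2R,3R)-3-{[tert-butyl(dimethyl)silyl]oxy}-2-methylpentan-1-ol | CC[C@@H](O[Si](C)(C)C(C)(C)C)[C@H](C)CO | intermediate
22 | tert-butyl{[(2S,3R)-1-iodo-2-methylpentan-3-yl]oxy}dimethylsilane | CC[C@@H](O[Si](C)(C)C(C)(C)C)[C@H](C)CI | intermediate
23 | [(2R,3R)-3-{[tert-butyl(dimethyl)silyl]oxy}-2-methylpentyl]lithium | CC[C@@H](O[Si](C)(C)C(C)(C)C)[C@H](C)C[Li] | intermediate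
24 | 6-[(1R,4R,5R,6S)-5-[(3R,4R)-4-{[tert-butyl(dimethyl)silyl]oxy}-1-hydroxy-3-methylhexyl]-2,4,6-trimethyl-7-oxabicyclo[4.1.0]hept-2-en-4-yl]-2-methoxy-3,5-dimethyl-4H-pyran-4-one (carbinol epimers) | CC[C@@H](O[Si](C)(C)C(C)(C)C)[C@H](C)CC(O)[C@@H]1[C@]2(C)O[C@@H]2C(C)=C[C@@]1(C)c1oc(OC)c(C)c(=O)c1C | intermediate
25 | 6-[(1R,4R,5S,6S)-5-[(3R,4R)-4-{[tert-butyl(dimethyl)silyl]oxy}-3-methylhexanoyl]-2,4,6-trimethyl-7-oxabicyclo[4.1.0]hept-2-en-4-yl]-2-methoxy-3,5-dimethyl-4H-pyran-4-one | CC[C@@H](O[Si](C)(C)C(C)(C)C)[C@H](C)CC(=O)[C@@H]1[C@]2(C)O[C@@H]2C(C)=C[C@@]1(C)c1oc(OC)c(C)c(=O)c1C | intermediate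
26 | potassium (Z)-enolate of 25 (oxygen cis to the chain) | CC[C@@H](O[Si](C)(C)C(C)(C)C)[C@H](C)/C=C(\[O-])[C@@H]1[C@]2(C)O[C@@H]2C(C)=C[C@@]1(C)c1oc(OC)c(C)c(=O)c1C.[K+] | intermediate
27 | (1Z,3R,4R)-4-{[tert-butyl(dimethyl)silyl]oxy}-1-[(1R,4R,5S,6S)-4-(6-methoxy-3,5-dimethyl-4-oxo-4H-pyran-2-yl)-2,4,6-trimethyl-7-oxabicyclo[4.1.0]hept-2-en-5-yl]-3-methylhex-1-en-1-yl trifluoromethanesulfonate | CC[C@@H](O[Si](C)(C)C(C)(C)C)[C@H](C)/C=C(\OS(=O)(=O)C(F)(F)F)[C@@H]1[C@]2(C)O[C@@H]2C(C)=C[C@@]1(C)c1oc(OC)c(C)c(=O)c1C | intermediate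
28 | 6-[(1R,4R,5S,6S)-5-[(2E,4R,5R)-5-{[tert-butyl(dimethyl)silyl]oxy}-4-methylhept-2-en-2-yl]-2,4,6-trimethyl-7-oxabicyclo[4.1.0]hept-2-en-4-yl]-2-methoxy-3,5-dimethyl-4H-pyran-4-one | CC[C@@H](O[Si](C)(C)C(C)(C)C)[C@H](C)/C=C(\C)[C@@H]1[C@]2(C)O[C@@H]2C(C)=C[C@@]1(C)c1oc(OC)c(C)c(=O)c1C | intermediate
29 | 6-[(1R,4R,5S,6S)-5-[(2E,4R,5R)-5-hydroxy-4-methylhept-2-en-2-yl]-2,4,6-trimethyl-7-oxabicyclo[4.1.0]hept-2-en-4-yl]-2-methoxy-3,5-dimethyl-4H-pyran-4-one | CC[C@@H](O)[C@H](C)/C=C(\C)[C@@H]1[C@]2(C)O[C@@H]2C(C)=C[C@@]1(C)c1oc(OC)c(C)c(=O)c1C | intermediate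
30 | 2-methoxy-3,5-dimethyl-6-[(1R,4R,5S,6S)-2,4,6-trimethyl-5-[(2E,4R)-4-methyl-5-oxohept-2-en-2-yl]-7-oxabicyclo[4.1.0]hept-2-en-4-yl]-4H-pyran-4-one | CCC(=O)[C@H](C)/C=C(\C)[C@@H]1[C@]2(C)O[C@@H]2C(C)=C[C@@]1(C)c1oc(OC)c(C)c(=O)c1C | target

**Totals**
Total step count: 18. Longest linear sequence: 14 steps (steps 1–8 and 13–18).

**Steps most likely to fail**

Step 5. The ylide may olefinate the acetyl carbonyl directly, add through its α-carbon, or merely deprotonate the γ-methyl group of 8; the ring diene may also migrate into conjugation with the ester, and the diastereomers may resist separation. Fallback (sets out from 8, returns at 13): Hosomi–Sakurai conjugate allylation of 8 with 2-(chloromethyl)-3-(trimethylsilyl)prop-1-ene (TiCl4, CH2Cl2, −78 °C) would put the CH2 terminus of the allylsilane on C4 and give the allylic chloride F1. PPh3 (NaI cat., MeCN, 60 °C) would convert it into the phosphonium chloride F2. One equivalent of KOt-Bu (THF, 0 °C) would trigger the intramolecular Wittig reaction onto the acetyl group and give the 2-methylidene cyclohexene ester F3 (C1=C6 in the ring, CH2= on C2). RhCl3·3H2O (cat., EtOH, 60 °C) would then move the exocyclic double bond into the ring to give 13, separated from its diastereomer as in the main route.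

Step 7. The Lewis-acidic vanadium may ionise the newly formed vinyl oxirane at C1, with capture by the neighbouring hydroxyl or by tert-butanol, and the distal C2=C3 alkene may be oxidised as well. Fallback (sets out from 14, returns at 15): Boc2O and DMAP (cat., MeCN, rt) would give the tert-butyl carbonate F4. IBr (toluene, −80 °C) would induce iodocarbonate cyclisation, the carbonate oxygen adding to C6 on the face of the tether and iodine to C1 anti to it, to give the iodo cyclic carbonate F5. K2CO3 in MeOH would cleave the carbonate, and the C6 alkoxide would displace iodide at C1 with inversion to close the oxirane cis to the CH2OH group, giving 15.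

Step 16. Zerovalent palladium may ionise the vinyl oxirane (π-allyl formation followed by methyl transfer or elimination) in competition with oxidative addition into the enol triflate, and the enol triflate of step 15 may form with imperfect geometry. Fallback (sets out from 16 and 22, returns at 28): MeMgBr (THF, −78 °C) would add to 16 to give the secondary carbinol F6, and buffered Dess–Martin oxidation would give the methyl ketone F7. In parallel 22 with 1-phenyl-1H-tetrazole-5-thiol and K2CO3 (DMF, rt) would give the tetrazolyl sulfide F8, and H2O2 with (NH4)6Mo7O24·4H2O (cat., EtOH) would give the tetrazolyl sulfone F9. Deprotonation of F9 with KN(SiMe3)2 (THF, −78 °C) and addition of F7 would form the trisubstituted alkene by Julia–Kocienski olefination without any transition metal, and 28 would be separated from its (Z)-isomer.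

**Further compounds**
F1 | step 5 | (1R,2S,5R)-2-isopropyl-5-methylcyclohexyl 2-acetyl-5-(chloromethyl)-3-(6-methoxy-3,5-dimethyl-4-oxo-4H-pyran-2-yl)-3-methylhex-5-enoate (diastereomer mixture) | C[C@@H]1CC[C@H]([C@@H](C1)OC(=O)C(C(C)=O)C(C)(c1oc(OC)c(C)c(=O)c1C)CC(=C)CCl)C(C)C
F2 | step 5 | {5-acetyl-6-[(1R,2S,5R)-2-isopropyl-5-methylcyclohexyl]oxy-4-(6-methoxy-3,5-dimethyl-4-oxo-4H-pyran-2-yl)-4-methyl-2-methylidene-6-oxohexyl}triphenylphosphonium chloride (diastereomer mixture) | C[C@@H]1CC[C@H]([C@@H](C1)OC(=O)C(C(C)=O)C(C)(c1oc(OC)c(C)c(=O)c1C)CC(=C)C[P+](c1ccccc1)(c1ccccc1)c1ccccc1)C(C)C.[Cl-]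
F3 | step 5 | (1R,2S,5R)-2-isopropyl-5-methylcyclohexyl 6-(6-methoxy-3,5-dimethyl-4-oxo-4H-pyran-2-yl)-2,6-dimethyl-4-methylidenecyclohex-2-ene-1-carboxylate (diastereomer mixture) | C[C@@H]1CC[C@H]([C@@H](C1)OC(=O)C1C(C)=CC(=C)CC1(C)c1oc(OC)c(C)c(=O)c1C)C(C)C
F4 | step 7 | tert-butyl [(1R,6R)-6-(6-methoxy-3,5-dimethyl-4-oxo-4H-pyran-2-yl)-2,4,6-trimethylcyclohexa-2,4-dien-1-yl]methyl carbonate | CC(C)(C)OC(=O)OC[C@@H]1C(C)=CC(C)=C[C@@]1(C)c1oc(OC)c(C)c(=O)c1C
F5 | step 7 | 8-iodo-5-(6-methoxy-3,5-dimethyl-4-oxo-4H-pyran-2-yl)-5,7,8a-trimethyl-4a,5,8,8a-tetrahydro-4H-1,3-benzodioxin-2-one (carbonate oxygen on C6 cis to the CH2O tether, iodine on C1 trans to it, pyranone trans to the tether) | O=C1OC[C@@H]2[C@](C)(O1)[C@@H](I)C(C)=C[C@@]2(C)c1oc(OC)c(C)c(=O)c1C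
F6 | step 16 | 6-[(1R,4R,5R,6S)-5-(1-hydroxyethyl)-2,4,6-trimethyl-7-oxabicyclo[4.1.0]hept-2-en-4-yl]-2-methoxy-3,5-dimethyl-4H-pyran-4-one (carbinol epimers) | CC(O)[C@@H]1[C@]2(C)O[C@@H]2C(C)=C[C@@]1(C)c1oc(OC)c(C)c(=O)c1C
F7 | step 16 | 6-[(1R,4R,5S,6S)-5-acetyl-2,4,6-trimethyl-7-oxabicyclo[4.1.0]hept-2-en-4-yl]-2-methoxy-3,5-dimethyl-4H-pyran-4-one | CC(=O)[C@@H]1[C@]2(C)O[C@@H]2C(C)=C[C@@]1(C)c1oc(OC)c(C)c(=O)c1C
F8 | step 16 | 5-{[(2S,3R)-3-{[tert-butyl(dimethyl)silyl]oxy}-2-methylpentyl]sulfanyl}-1-phenyl-1H-tetrazole | CC[C@@H](O[Si](C)(C)C(C)(C)C)[C@H](C)CSc1nnnn1-c1ccccc1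
F9 | step 16 | 5-{[(2S,3R)-3-{[tert-butyl(dimethyl)silyl]oxy}-2-methylpentyl]sulfonyl}-1-phenyl-1H-tetrazole | CC[C@@H](O[Si](C)(C)C(C)(C)C)[C@H](C)CS(=O)(=O)c1nnnn1-c1ccccc1
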